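- In this closed, stirred vessel you read [target] at each time, with the same scatter at every point, so watch whole curves rather than one early point.

| flask | substrate | partner | time |
|---|---|---|---|
| winter | 1.00 M | 2.00 M |  |
| summer | 3.00 M | 2.00 M |  |
| spring | 1.00 M | 1.00 M |  |
| dawn | 1.00 M | 2.00 M | 100 min |

| run | time / min | [target] / M |
|---|---|---|
| winter run | 4.2 | 0.201 |
| winter run | 8.5 | 0.312 |
| winter run | 13 | 0.429 |
| winter run | 17 | 0.459 |
| winter run | 21 | 0.505 |
| winter run | 26 | 0.538 |
| winter run | 30 | 0.545 |
| winter run | 34 | 0.566 |
| summer run | 4.2 | 0.529 |
| summer run | 8.5 | 0.853 |
| summer run | 13 | 1.041 |
| summer run | 17 | 1.150 |
| summer run | 21 | 1.169 |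
| summer run | 26 | 1.193 |
| summer run | 30 | 1.190 |
| summer run | 34 | 1.187 |
| spring run | 4.2 | 0.123 |
| spring run | 8.5 | 0.222 |
| spring run | 13 | 0.293 |
| spring run | 17 | 0.327 |
| spring run | 21 | 0.345 |
| spring run | 26 | 0.343 |
| spring run | 30 | 0.366 |
| spring run | 34 | 0.367 |

(readings scatter by 0.01 M)

1. how the opening rate goes with [partner] round the charge of the winter run: the exponent of the rate at two percent of substrate gone to target
2. how the opening rate goes with [substrate] round the charge of the winter run: the exponent of the rate at two percent of substrate gone to target (one fixed amount of target, the same in the runs compared)
3. target in the dawn run at 100 min, as a share of the substrate charged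

- Overall: substrate + partner -> target.
- Constant volume, constant temperature.
- The analysis sees a species whether free or bound.
- An order is taken over about fifteen percent of the charge, up and down.

- The bench habit is to take the mean rate up to the first reading. But in the winter run that reading already stands at 20.1% of the substrate, ten times the two percent asked about.
- So replace each curve by its mean instead: 0.444 M for the winter run, 0.298 M for the spring run and 1.04 M for the summer run.
- Winter against spring, where the partner charge differs, gives 0.575. Call this the mean-curve order: for two runs that differ in the charge of one species, with the other charge held fixed, the logarithm of the ratio of the two curve means over the logarithm of the ratio of the two differing charges. It can stand for the opening order if the ratio of the two curves stays flat along time.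
- So test that. Winter over spring, on summed readings, gives 1.45 up to 17 min and 1.52 after it.
- Summer over winter falls from 2.55 to 2.20, a larger drift. I take that pair to lie past the border and read its mean-curve order of 0.773 as low. The summer-over-winter ratio up to 17 min gives an order of 0.852, and the ratio at the first reading is 2.63, so I put the substrate order above 0.852.
- The dawn run repeats the winter charge, so I take the last winter reading, 56.6% of the substrate, as my figure for 100 min.
- The forecast gives 0.75 for the partner order, 0.95 for the substrate order and 57.5% for the dawn run, with its orders from “Early rates, estimated from the first points”. Its partner order stands above mine.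
- The flask gives 0.54 for the partner order, 1.0 for the substrate order and 57.2% for the dawn run.

    substrate + partner → target (0.2784 M⁻¹ min⁻¹)
    target + partner → side product (0.06360 M⁻¹ min⁻¹)
    2 partner ⇌ idle reagent dimer, settled at all times (23.70 M⁻¹)
    partner → lost reagent (0.3246 min⁻¹)

- The mean-curve order of 0.575 lies 0.0350 above the partner order, while the summer pair's 0.773 lies 0.227 below the substrate order. In the winter run, substrate and partner made target, reaching a quarter of the substrate charged at 6.07 min and half at 20.9 min, while partner also went to lost reagent and target went on to side product. In the dawn run, target at 100 min stands at 57.2% of the substrate charged.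

All runs are calculated from invented constants; scatter was added.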